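**Retrosynthetic overview**
1. The three benzyl ethers come off last. Before that, C3 and C3'' are set together by kinetic C-protonation of the 4,4''-bis(silyloxy)-3,3''-bi(2H-chromene), anti to the pseudo-axial aryl groups at C2 and C2'', which gives the 2,3-cis/2'',3''-cis array.
2. Key disconnection: ring C of the 5,7-dioxygenated unit (unit 1) is cut at O1–C8a and C3–C4. This leads to a carbinol that already holds the finished 5-hydroxy-7-methoxy unit (unit 2, double-primed locants) as a 3''-ylidene flavanone, and to 2,4-bis(benzyloxy)-6-fluorobenzaldehyde. Forward: SNAr etherification, then intramolecular Stetter closure in the same flask.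
3. Enabling feature: on ring A, C8a is ortho to the carbon that carries C4 and meta to both ring-A oxygens, so a fluoride there is displaced while C4 is a formyl group. C3 is the β-carbon of the exocyclic C3=C3'' enone of ring C'' (C4''=O) and lies three atoms (O1–C2–C3) from C8a, so the acyl anion generated at C4 closes a six-membered ring on it.
4. Ring C'' comes from SNAr etherification and carbene-catalysed hydroacylation of an internal alkyne (C4''–C3''). C2 and C2'' come from two catalytic asymmetric alkynylations of 4-methoxybenzaldehyde.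
5. Order of ring formation: rings A, B, A'', B'' are bought; ring C'' is closed first, ring C second.

Key step: step 11

Remark: (R,R)-ProPhenol is assumed to be the ligand antipode that delivers the alkynyl group to the aldehyde face giving (S)-3 in step 1 and the (1S)-centre of 6 in step 4; if the sense is the opposite, its mirror image is used in both steps.
Remark: the two carbinol carbons keep their geometry from steps 1 and 4 to the target; their CIP descriptors change along the way (S in 3, 4 and 6, R in the terminal alkyne 5, R in the target) only because the ranking of the neighbouring carbon changes.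

**Step 1**
Reactants: 1 4-methoxybenzaldehyde; 2 ethynyltrimethylsilane
Product: 3 (S)-1-(4-methoxyphenyl)-3-(trimethylsilyl)prop-2-yn-1-ol
Conditions: ZnMe2 (3 equiv), (R,R)-ProPhenol [2,6-bis{[(2R)-2-(hydroxydiphenylmethyl)pyrrolidin-1-yl]methyl}-4-methylphenol, 20 mol %], Ph3PO (40 mol %), toluene, 4 °C; aq. NH4Cl
Reagents that add atoms: none
Why: Catalytic asymmetric alkynylation of an aryl aldehyde by an alkynylzinc under a dinuclear zinc–aminoalcohol catalyst should set the carbinol centre (the future C2) by catalyst control.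

**Step 2**
Reactants: 3 (S)-1-(4-methoxyphenyl)-3-(trimethylsilyl)prop-2-yn-1-ol
Product: 4 (S)-tert-butyl{[1-(4-methoxyphenyl)-3-(trimethylsilyl)prop-2-yn-1-yl]oxy}dimethylsilane
Conditions: TBSCl, imidazole, DMF, 0 °C to rt
Reagents that add atoms: tert-butyldimethylsilyl chloride (TBSCl), CC(C)(C)[Si](C)(C)Cl
Why: Standard O-silylation of a secondary alcohol, which does not touch the stereocentre.

**Step 3**
Reactants: 4 (S)-tert-butyl{[1-(4-methoxyphenyl)-3-(trimethylsilyl)prop-2-yn-1-yl]oxy}dimethylsilane
Product: 5 (R)-tert-butyl{[1-(4-methoxyphenyl)prop-2-yn-1-yl]oxy}dimethylsilane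
Conditions: K2CO3 (cat.), MeOH, rt
Reagents that add atoms: none
Why: Methanolysis of the alkynyl C–Si bond (protodesilylation) is selective for the alkynylsilane, and the silyl ether should survive; the geometry of the stereocentre is unchanged and only its descriptor switches because the ethynyl group now ranks below the aryl group.

**Step 4**
Reactants: 5 (R)-tert-butyl{[1-(4-methoxyphenyl)prop-2-yn-1-yl]oxy}dimethylsilane; 1 4-methoxybenzaldehyde
Product: 6 (1S,4S)-4-[(tert-butyldimethylsilyl)oxy]-1,4-bis(4-methoxyphenyl)but-2-yn-1-ol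
Conditions: ZnMe2 (3 equiv), (R,R)-ProPhenol (20 mol %), Ph3PO (40 mol %), toluene, 4 °C; aq. NH4Cl
Reagents that add atoms: none
Why: A second catalytic asymmetric alkynylation sets the new carbinol centre (the future C2'') by catalyst control, the existing silyloxy centre being four atoms away, and leaves the two oxygens differentiated.

**Step 5**
Reactants: 7 2,6-difluoro-4-methoxybenzaldehyde; 8 benzyl alcohol
Product: 9 2-(benzyloxy)-6-fluoro-4-methoxybenzaldehyde
Conditions: KOC(CH3)3 (1.0 equiv), THF, −20 °C to rt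
Reagents that add atoms: none
Why: SNAr of benzyloxide at a fluorine ortho to the formyl group should stop after one substitution because the new alkoxy group lowers the acceptor strength of the formyl group.

**Step 6**
Reactants: 10 2,6-difluoro-4-hydroxybenzaldehyde
Product: 11 4-(benzyloxy)-2,6-difluorobenzaldehyde
Conditions: BnBr (1.1 equiv), K2CO3 (1.5 equiv), DMF, rt
Reagents that add atoms: benzyl bromide (BnBr), BrCc1ccccc1
Why: Williamson O-benzylation of the acidic para-hydroxy group (phenoxide, SN2 at the benzylic bromide) fixes the 4-benzyloxy group before any fluoride is displaced, so the later substitution pattern is unambiguous.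

**Step 7**
Reactants: 11 4-(benzyloxy)-2,6-difluorobenzaldehyde; 8 benzyl alcohol
Product: 12 2,4-bis(benzyloxy)-6-fluorobenzaldehyde
Conditions: KOC(CH3)3 (1.0 equiv), THF, −20 °C to rt
Reagents that add atoms: none
Why: SNAr of benzyloxide at one of the two equivalent fluorines ortho to the formyl group can give only one regioisomer and should stop after one substitution because the new alkoxy group lowers the acceptor strength of the formyl group.

**Step 8**
Reactants: 6 (1S,4S)-4-[(tert-butyldimethylsilyl)oxy]-1,4-bis(4-methoxyphenyl)but-2-yn-1-ol; 9 2-(benzyloxy)-6-fluoro-4-methoxybenzaldehyde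
Product: 13 2-(benzyloxy)-6-{[(1S,4S)-4-[(tert-butyldimethylsilyl)oxy]-1,4-bis(4-methoxyphenyl)but-2-yn-1-yl]oxy}-4-methoxybenzaldehyde
Conditions: NaH (1.0 equiv), DMF, 0 to 50 °C
Reagents that add atoms: none
Why: SNAr etherification by the propargylic alkoxide at the fluorine ortho to the formyl group (meta to both alkoxy groups) forms O1''–C8a'' at oxygen, so the carbinol carbon keeps its configuration.

**Step 9**
Reactants: 13 2-(benzyloxy)-6-{[(1S,4S)-4-[(tert-butyldimethylsilyl)oxy]-1,4-bis(4-methoxyphenyl)but-2-yn-1-yl]oxy}-4-methoxybenzaldehyde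
Product: 14 (2S,3E)-5-(benzyloxy)-3-[(2R)-2-[(tert-butyldimethylsilyl)oxy]-2-(4-methoxyphenyl)ethylidene]-7-methoxy-2-(4-methoxyphenyl)chroman-4-one
Conditions: 3-(2,4,6-trimethylphenyl)-5,6,7,8-tetrahydro-4H-cyclohepta[d][1,3]thiazol-3-ium perchlorate (10 mol %), K2CO3 (20 mol %), THF, 70 °C
Reagents that add atoms: none
Why: Carbene-catalysed intramolecular hydroacylation of an unactivated alkyne (6-exo-dig, concerted syn transfer of acyl and hydrogen from the Breslow intermediate) should close ring C'' and give the (E)-alkylidene ketone without touching either carbinol centre.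

**Step 10**
Reactants: 14 (2S,3E)-5-(benzyloxy)-3-[(2R)-2-[(tert-butyldimethylsilyl)oxy]-2-(4-methoxyphenyl)ethylidene]-7-methoxy-2-(4-methoxyphenyl)chroman-4-one
Product: 15 (2S,3E)-5-(benzyloxy)-3-[(2R)-2-hydroxy-2-(4-methoxyphenyl)ethylidene]-7-methoxy-2-(4-methoxyphenyl)chroman-4-one
Conditions: HF·pyridine, pyridine, THF, 0 °C
Reagents that add atoms: none
Why: Buffered acidic fluoride desilylation frees the carbinol without exposing the γ-oxygenated enone to base.

**Step 11**
Reactants: 15 (2S,3E)-5-(benzyloxy)-3-[(2R)-2-hydroxy-2-(4-methoxyphenyl)ethylidene]-7-methoxy-2-(4-methoxyphenyl)chroman-4-one; 12 2,4-bis(benzyloxy)-6-fluorobenzaldehyde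
Product: 17 (2R,2''R)-5,7,5''-tris(benzyloxy)-7''-methoxy-2,2''-bis(4-methoxyphenyl)-[3,3''-bichromane]-4,4''-dione (C3/C3'' epimer mixture), via aryl ether aldehyde 16 (not isolated)
Conditions: NaH (1.0 equiv), DMF, 0 °C, then 12, 0 to 40 °C; then 3-(2,4,6-trimethylphenyl)-5,6,7,8-tetrahydro-4H-cyclohepta[d][1,3]thiazol-3-ium perchlorate (20 mol %), K2CO3 (30 mol %), 60 °C, same flask
Reagents that add atoms: none
Why: The sodium alkoxide of 15 displaces the fluoride of 12 by SNAr at the carbon ortho to the formyl group and meta to both benzyloxy groups, which forms O1–C8a with retention at C2 and gives 16. The thiazol-2-ylidene then turns the formyl group into a Breslow acyl-anion equivalent that adds to C3, the β-carbon of the exocyclic C3=C3'' enone, and proton transfer to C3'' with loss of the carbene gives the 1,4-diketone; this is an intramolecular Stetter reaction of the kind used to make chroman-4-ones from salicylaldehyde-derived γ-aryloxy enones. Ring C is closed in the 6-exo-trig mode by the C3–C4 bond, the O1–C8a bond being made intermolecularly just before. C3 is formed under two opposing influences (delivery from the O1 side of C2 and shielding by the pseudo-axial aryl group at C2''), and C3'' by protonation of an enol, so neither centre is relied on here and both are re-set in step 12, while C2 and C2'' are not touched. The step needs O-arylation to precede any C–H deprotonation at the γ-position of the enone and Stetter closure to beat benzoin coupling; irreversible alkoxide formation at low temperature, the single fluoride on 12 and the six-membered tether should secure this.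

**Step 12**
Reactants: 17 (2R,2''R)-5,7,5''-tris(benzyloxy)-7''-methoxy-2,2''-bis(4-methoxyphenyl)-[3,3''-bichromane]-4,4''-dione (C3/C3'' epimer mixture)
Product: 19 (2R,3R,2''R,3''R)-5,7,5''-tris(benzyloxy)-7''-methoxy-2,2''-bis(4-methoxyphenyl)-[3,3''-bichromane]-4,4''-dione, via bis(trimethylsilyl) dienol ether 18 (not isolated)
Conditions: TMSOTf (4 equiv), Et3N (6 equiv), CH2Cl2, 0 °C to rt; then 1 M HCl, THF, −40 to 0 °C
Reagents that add atoms: none
Why: Soft enolisation of both ketones (silyl triflate/amine) converges all C3/C3'' epimers to one dienol ether in which A(1,2) strain holds each C2/C2'' aryl group pseudo-axial, and kinetic C-protonation of each enol ether anti to that aryl group places H3 trans and the C3 substituent cis to it, which should set C3 and C3'' as R from the (R)-centres at C2 and C2''.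

**Step 13**
Reactants: 19 (2R,3R,2''R,3''R)-5,7,5''-tris(benzyloxy)-7''-methoxy-2,2''-bis(4-methoxyphenyl)-[3,3''-bichromane]-4,4''-dione
Product: 20 (2R,3R,2''R,3''R)-5,7,5''-trihydroxy-7''-methoxy-2,2''-bis(4-methoxyphenyl)-[3,3''-bichromane]-4,4''-dione (target)
Conditions: H2 (1 atm), Pd/C (10 wt% palladium on carbon), EtOAc–MeOH, rt
Reagents that add atoms: none
Why: Neutral hydrogenolysis of the three aryl benzyl ethers should free the phenols without enolising the ketones, so the four stereocentres are kept.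

**Compound list**
1 | 4-methoxybenzaldehyde | COc1ccc(C=O)cc1 | starting material
2 | ethynyltrimethylsilane | C#C[Si](C)(C)C | starting material
3 | (S)-1-(4-methoxyphenyl)-3-(trimethylsilyl)prop-2-yn-1-ol | COc1ccc(cc1)[C@H](O)C#C[Si](C)(C)C | intermediate
4 | (S)-tert-butyl{[1-(4-methoxyphenyl)-3-(trimethylsilyl)prop-2-yn-1-yl]oxy}dimethylsilane | COc1ccc(cc1)[C@H](O[Si](C)(C)C(C)(C)C)C#C[Si](C)(C)C | intermediate
5 | (R)-tert-butyl{[1-(4-methoxyphenyl)prop-2-yn-1-yl]oxy}dimethylsilane | COc1ccc(cc1)[C@H](O[Si](C)(C)C(C)(C)C)C#C | intermediate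
6 | (1S,4S)-4-[(tert-butyldimethylsilyl)oxy]-1,4-bis(4-methoxyphenyl)but-2-yn-1-ol | COc1ccc(cc1)[C@H](O[Si](C)(C)C(C)(C)C)C#C[C@@H](O)c1ccc(OC)cc1 | intermediate
7 | 2,6-difluoro-4-methoxybenzaldehyde | COc1cc(F)c(C=O)c(F)c1 | starting material
8 | benzyl alcohol | OCc1ccccc1 | starting material
9 | 2-(benzyloxy)-6-fluoro-4-methoxybenzaldehyde | COc1cc(F)c(C=O)c(OCc2ccccc2)c1 | intermediate
10 | 2,6-difluoro-4-hydroxybenzaldehyde | O=Cc1c(F)cc(O)cc1F | starting material
11 | 4-(benzyloxy)-2,6-difluorobenzaldehyde | O=Cc1c(F)cc(OCc2ccccc2)cc1F | intermediate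
12 | 2,4-bis(benzyloxy)-6-fluorobenzaldehyde | O=Cc1c(F)cc(OCc2ccccc2)cc1OCc1ccccc1 | intermediate
13 | 2-(benzyloxy)-6-{[(1S,4S)-4-[(tert-butyldimethylsilyl)oxy]-1,4-bis(4-methoxyphenyl)but-2-yn-1-yl]oxy}-4-methoxybenzaldehyde | COc1ccc(cc1)[C@H](O[Si](C)(C)C(C)(C)C)C#C[C@@H](Oc1cc(OC)cc(OCc2ccccc2)c1C=O)c1ccc(OC)cc1 | intermediate
14 | (2S,3E)-5-(benzyloxy)-3-[(2R)-2-[(tert-butyldimethylsilyl)oxy]-2-(4-methoxyphenyl)ethylidene]-7-methoxy-2-(4-methoxyphenyl)chroman-4-one | COc1ccc(cc1)[C@H](O[Si](C)(C)C(C)(C)C)/C=C1/C(=O)c2c(OCc3ccccc3)cc(OC)cc2O[C@H]1c1ccc(OC)cc1 | intermediate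
15 | (2S,3E)-5-(benzyloxy)-3-[(2R)-2-hydroxy-2-(4-methoxyphenyl)ethylidene]-7-methoxy-2-(4-methoxyphenyl)chroman-4-one | COc1ccc(cc1)[C@H](O)/C=C1/C(=O)c2c(OCc3ccccc3)cc(OC)cc2O[C@H]1c1ccc(OC)cc1 | intermediate
16 | 2,4-bis(benzyloxy)-6-{(1R,2E)-2-[(2S)-5-(benzyloxy)-7-methoxy-2-(4-methoxyphenyl)-4-oxochroman-3-ylidene]-1-(4-methoxyphenyl)ethoxy}benzaldehyde | COc1ccc(cc1)[C@H](Oc1cc(OCc2ccccc2)cc(OCc2ccccc2)c1C=O)/C=C1/C(=O)c2c(OCc3ccccc3)cc(OC)cc2O[C@H]1c1ccc(OC)cc1 | intermediate (not isolated)
17 | (2R,2''R)-5,7,5''-tris(benzyloxy)-7''-methoxy-2,2''-bis(4-methoxyphenyl)-[3,3''-bichromane]-4,4''-dione, C3/C3'' epimer mixture (C3 and C3'' left open in the SMILES) | COc1ccc([C@@H]2Oc3cc(OCc4ccccc4)cc(OCc4ccccc4)c3C(=O)C2C2C(=O)c3c(OCc4ccccc4)cc(OC)cc3O[C@H]2c2ccc(OC)cc2)cc1 | intermediate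
18 | (2S,2''S)-5,7,5''-tris(benzyloxy)-7''-methoxy-2,2''-bis(4-methoxyphenyl)-4,4''-bis(trimethylsilyloxy)-2H,2''H-3,3''-bichromene (geometry at C2 and C2'' as in 17) | COc1ccc([C@@H]2Oc3cc(OCc4ccccc4)cc(OCc4ccccc4)c3C(O[Si](C)(C)C)=C2C2=C(O[Si](C)(C)C)c3c(OCc4ccccc4)cc(OC)cc3O[C@H]2c2ccc(OC)cc2)cc1 | intermediate (not isolated)
19 | (2R,3R,2''R,3''R)-5,7,5''-tris(benzyloxy)-7''-methoxy-2,2''-bis(4-methoxyphenyl)-[3,3''-bichromane]-4,4''-dione | COc1ccc([C@@H]2Oc3cc(OCc4ccccc4)cc(OCc4ccccc4)c3C(=O)[C@@H]2[C@H]2C(=O)c3c(OCc4ccccc4)cc(OC)cc3O[C@H]2c2ccc(OC)cc2)cc1 | intermediate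
20 | (2R,3R,2''R,3''R)-5,7,5''-trihydroxy-7''-methoxy-2,2''-bis(4-methoxyphenyl)-[3,3''-bichromane]-4,4''-dione | COc1ccc([C@@H]2Oc3cc(O)cc(O)c3C(=O)[C@@H]2[C@H]2C(=O)c3c(O)cc(OC)cc3O[C@H]2c2ccc(OC)cc2)cc1 | target

**Step count**
Total step count: 13. Longest linear sequence: 10 steps (steps 1–4 and 8–13).

**Steps most likely to fail**

(a) Step 11. The SNAr at the hindered allylic alkoxide of 15 may be slow on the donor-substituted fluoroarene, so that base-induced isomerisation of the γ-oxygenated enone (loss of the C2 centre) competes. Carbene addition to the di-ortho-alkoxy aldehyde of 16 may also be slow. The fallback moves the etherification ahead of any enone. It sets out from 13, which is desilylated (HF·pyridine) to 2-(benzyloxy)-6-{[(1S,4S)-4-hydroxy-1,4-bis(4-methoxyphenyl)but-2-yn-1-yl]oxy}-4-methoxybenzaldehyde F1. The robust propargylic alkoxide of F1 (NaH, DMF) is arylated with 12 to the bis(aryl ether) dialdehyde 2,4-bis(benzyloxy)-6-{[(1S,4S)-4-[3-(benzyloxy)-2-formyl-5-methoxyphenoxy]-1,4-bis(4-methoxyphenyl)but-2-yn-1-yl]oxy}benzaldehyde F2. The same thiazolium carbene (K2CO3, THF, 70 °C) then runs a hydroacylation–Stetter cascade, one formyl group adding across the alkyne and the other closing on the enone so formed. Whichever aldehyde reacts first, the constitution is the same, and the fallback comes back to the route at 17.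

(b) Step 9. Formation of the Breslow intermediate from the 2,6-dialkoxybenzaldehyde may be slow, and the carbonate may isomerise the propargylic ether to an allenyl ether. The fallback replaces the polar carbene pathway by a neutral radical chain. It sets out from 13: tert-dodecanethiol (polarity-reversal catalyst) and azobisisobutyronitrile in chlorobenzene at 80 °C generate the acyl radical, which cyclises 6-exo-dig onto the alkyne; the vinyl radical takes hydrogen from the thiol. This should give 14 together with its geometrical isomer (2S,3Z)-5-(benzyloxy)-3-[(2R)-2-[(tert-butyldimethylsilyl)oxy]-2-(4-methoxyphenyl)ethylidene]-7-methoxy-2-(4-methoxyphenyl)chroman-4-one F3, which reversible thiyl addition should funnel to the more stable (E)-isomer. The fallback comes back to the route at 14.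

(c) Step 12. The silyl triflate may ionise the 4-methoxybenzylic C2–O1 and C2''–O1'' bonds (erosion at C2/C2''), and enolisation of the two hindered tertiary α-CH groups may stay incomplete. The fallback reaches the dienol without a Lewis acid and without deprotonation. It sets out from 17, which is dehydrogenated with SeO2 (dioxane, 80 °C; the usual conversion of a 1,4-diketone into an ene-1,4-dione) to 5,7,5''-tris(benzyloxy)-7''-methoxy-2,2''-bis(4-methoxyphenyl)-[3,3''-bichromanylidene]-4,4''-dione F4. Zinc dust in acetic acid at 0 °C then reduces the ene-dione through its zinc dienolate/dienol, whose two C-protonations are again directed anti to the pseudo-axial aryl groups. The fallback comes back to the route at 19.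

**Further compounds**
F1 | step 11 | 2-(benzyloxy)-6-{[(1S,4S)-4-hydroxy-1,4-bis(4-methoxyphenyl)but-2-yn-1-yl]oxy}-4-methoxybenzaldehyde | COc1ccc(cc1)[C@H](O)C#C[C@@H](Oc1cc(OC)cc(OCc2ccccc2)c1C=O)c1ccc(OC)cc1
F2 | step 11 | 2,4-bis(benzyloxy)-6-{[(1S,4S)-4-[3-(benzyloxy)-2-formyl-5-methoxyphenoxy]-1,4-bis(4-methoxyphenyl)but-2-yn-1-yl]oxy}benzaldehyde | COc1ccc(cc1)[C@H](Oc1cc(OCc2ccccc2)cc(OCc2ccccc2)c1C=O)C#C[C@@H](Oc1cc(OC)cc(OCc2ccccc2)c1C=O)c1ccc(OC)cc1
F3 | step 9 | (2S,3Z)-5-(benzyloxy)-3-[(2R)-2-[(tert-butyldimethylsilyl)oxy]-2-(4-methoxyphenyl)ethylidene]-7-methoxy-2-(4-methoxyphenyl)chroman-4-one | COc1ccc(cc1)[C@H](O[Si](C)(C)C(C)(C)C)/C=C1\C(=O)c2c(OCc3ccccc3)cc(OC)cc2O[C@H]1c1ccc(OC)cc1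
F4 | step 12 | 5,7,5''-tris(benzyloxy)-7''-methoxy-2,2''-bis(4-methoxyphenyl)-[3,3''-bichromanylidene]-4,4''-dione (C2 and C2'' geometry as in 17, alkene geometry open) | COc1ccc([C@@H]2Oc3cc(OCc4ccccc4)cc(OCc4ccccc4)c3C(=O)C2=C2C(=O)c3c(OCc4ccccc4)cc(OC)cc3O[C@H]2c2ccc(OC)cc2)cc1
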